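**Plan**

- Retrosynthesis: the aroyl C–C bond at C4 is cut first (aryllithium plus N-methoxy-N-methylamide), then O1–C2 and C4–C5 of the oxolane in one operation (aryl cyclopropane-1,1-diester plus formaldehyde), and last the two cyclopropane bonds to the malonate carbon (cinnamaldehyde plus bromomalonate).
- Enabling feature: C2 is a benzylic ether carbon carrying a 4-oxygenated aryl ring (cation-stabilising donor), C4 carries the carbonyl group (acceptor, carried as a malonate), and C5 is an unsubstituted OCH2 between O1 and C4 that formaldehyde can deliver.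
- Forward: syringaldehyde → cinnamaldehyde → trans cyclopropane diester (a temporary three-membered ring) → oxolane ring by (3+2) annulation (the only ring of the target) → one ester removed, the other turned into the aroyl group → deprotection.
- Stereochemistry: C3 comes from the organocatalytic cyclopropanation ((S)-diarylprolinol silyl ether); C2 is set trans to the C3 substituent under thermodynamic control in the annulation; C4 is set trans to C3 by base equilibration of the ketone, giving the all-trans (2S,3R,4S) target.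

Key step: step 6

Remark: ring locants follow the target (O1, C2 aryl, C3 CH2O, C4 carbonyl-bearing, C5 H2; cyclopropane C1 becomes C4) and not lowest-locant rules; Ar = 4-(benzyloxy)-3,5-dimethoxyphenyl, TBDPS = tert-butyldiphenylsilyl; formaldehyde is charged as paraformaldehyde.

**Route**

Step 1
Reactants: 1 syringaldehyde (4-hydroxy-3,5-dimethoxybenzaldehyde)
Product: 2 4-(benzyloxy)-3,5-dimethoxybenzaldehyde
Conditions: BnBr, K2CO3, DMF, 60 °C
Reagents that add atoms: benzyl bromide, BrCc1ccccc1
Why: Williamson O-alkylation of the phenoxide masks the phenol as a benzyl ether that lasts until the final hydrogenolysis; no stereocentre is involved.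

Step 2
Reactants: 2 4-(benzyloxy)-3,5-dimethoxybenzaldehyde
Product: 3 (E)-3-[4-(benzyloxy)-3,5-dimethoxyphenyl]prop-2-enal
Conditions: Ph3P=CHCHO (1.2 equiv), toluene, 90 °C
Reagents that add atoms: (triphenylphosphoranylidene)acetaldehyde, O=CC=P(c1ccccc1)(c1ccccc1)c1ccccc1
Why: Wittig olefination with the stabilised formylmethylene ylide should give the (E)-enal, and the small excess of ylide limits a second homologation.

Step 3
Reactants: 3 (E)-3-Ar-prop-2-enal; 4 dimethyl bromomalonate
Product: 5 dimethyl (2S,3R)-2-Ar-3-formylcyclopropane-1,1-dicarboxylate (aryl and formyl trans)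
Conditions: (S)-2-[diphenyl(trimethylsilyloxy)methyl]pyrrolidine (20 mol %), 2,6-lutidine, CH2Cl2, 0 °C → rt
Reagents that add atoms: none
Why: Organocatalytic Michael-initiated ring closure (iminium then enamine catalysis): the (S)-catalyst shields the Re face of the β-carbon of the (E)-iminium ion, the bromomalonate anion adds to the Si face, and the enamine then displaces bromide (3-exo-tet), which sets C2 and C3 as the trans (2S,3R) cyclopropane.

Step 4
Reactants: 5 dimethyl (2S,3R)-2-Ar-3-formylcyclopropane-1,1-dicarboxylate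
Product: 6 dimethyl (2S,3R)-2-Ar-3-(hydroxymethyl)cyclopropane-1,1-dicarboxylate
Conditions: NaBH4, MeOH–THF, −20 °C; AcOH quench
Reagents that add atoms: none
Why: Chemoselective borohydride reduction of the aldehyde beside two methyl esters, run cold and quenched with acid so that the alkoxide does not lactonise onto the cis ester; no stereocentre is touched.

Step 5
Reactants: 6 dimethyl (2S,3R)-2-Ar-3-(hydroxymethyl)cyclopropane-1,1-dicarboxylate
Product: 7 dimethyl (2S,3R)-2-Ar-3-(TBDPS-oxymethyl)cyclopropane-1,1-dicarboxylate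
Conditions: TBDPSCl, imidazole, CH2Cl2, 0 °C → rt
Reagents that add atoms: tert-butyl(chloro)diphenylsilane, CC(C)(C)[Si](Cl)(c1ccccc1)c1ccccc1
Why: Silylation of the primary alcohol under near-neutral imidazole conditions avoids the lactonisation that an alkoxide etherification would cause and installs a group that tolerates Lewis acid, hot chloride, organometallics and base.

Step 6
Reactants: 7 dimethyl (2S,3R)-2-Ar-3-(TBDPS-oxymethyl)cyclopropane-1,1-dicarboxylate; 8 formaldehyde
Product: 9 dimethyl (2S,3R)-2-Ar-3-(TBDPS-oxymethyl)oxolane-4,4-dicarboxylate (2,3-trans)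
Conditions: (CH2O)n (5 equiv), Sn(OTf)2 (10 mol %), ClCH2CH2Cl, rt → 50 °C
Reagents that add atoms: none
Why: Sn(OTf)2 chelates the geminal diester and polarises the bond between C1 and the aryl-bearing C2 of the cyclopropane, which the trialkoxyaryl donor lets open to (or close to) a benzylic cation/tin malonate enolate pair; the formaldehyde oxygen bonds to C2 (O1–C2) and the malonate carbon then adds to the resulting oxocarbenium carbon (C4–C5). The closest known reaction type is the Lewis acid catalysed (3+2) annulation of 2-arylcyclopropane-1,1-diesters with aldehydes to oxolane diesters, which is established for 2,3-disubstituted cyclopropanes and for aliphatic aldehydes, formaldehyde being the smallest member of the aldehyde class. The oxolane ring closes in the C4–C5 bond formation as a 5-endo-trig attack of the enolate carbon on the oxocarbenium ion, the same closure as in the parent annulation. C2 is the only new stereocentre and is controlled by the resident C3 centre under thermodynamic control: a tight-ion-pair SN2-like course would invert C2 and deliver the 2,3-cis adduct from the trans cyclopropane, so the mixture is kept warm with the triflate so that the benzylic C2–O1 bond of any cis adduct re-ionises and re-closes to the more stable 2,3-trans isomer, either C2 epimer of the cyclopropane converging on 9. The step needs cleavage of C1–C2 and not C1–C3 and an untouched C3, and the substrate secures both because only C2 carries a cation-stabilising aryl group and C3 is never part of a breaking bond. Excess paraformaldehyde keeps enough monomeric aldehyde present to outrun proton loss from the zwitterion to the styrene isomer.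

Step 7
Reactants: 9 dimethyl (2S,3R)-2-Ar-3-(TBDPS-oxymethyl)oxolane-4,4-dicarboxylate
Product: 10 methyl (2S,3R)-2-Ar-3-(TBDPS-oxymethyl)oxolane-4-carboxylate as a mixture of C4 epimers
Conditions: LiCl, H2O, DMSO, 150 °C
Reagents that add atoms: none
Why: Krapcho dealkoxycarbonylation (chloride SN2 at one methyl ester, loss of CO2, protonation of the ester enolate) removes one ester, ring-opening β-elimination of O1 being disfavoured because the C5–O1 bond lies in the nodal plane of the exocyclic enolate; C4 is left as an epimer mixture to be settled in step 11.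

Step 8
Reactants: 10 methyl (2S,3R)-2-Ar-3-(TBDPS-oxymethyl)oxolane-4-carboxylate
Product: 11 (2S,3R)-2-Ar-3-(TBDPS-oxymethyl)-N-methoxy-N-methyloxolane-4-carboxamide as a mixture of C4 epimers
Conditions: MeNHOMe·HCl, iPrMgCl, THF, −20 → 0 °C
Reagents that add atoms: N,O-dimethylhydroxylamine hydrochloride, CNOC.Cl
Why: Direct aminolysis of the methyl ester by the chloromagnesium amide of N,O-dimethylhydroxylamine (Weinreb amide formation from an ester) works on α-branched esters at low temperature, and the C4 configuration is immaterial at this stage.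

Step 9
Reactants: 12 4-bromo-2,6-dimethoxyphenol
Product: 13 2-(benzyloxy)-5-bromo-1,3-dimethoxybenzene
Conditions: BnBr, K2CO3, DMF, 60 °C
Reagents that add atoms: benzyl bromide, BrCc1ccccc1
Why: Williamson O-benzylation of the phenol gives an aryl bromide whose oxygen function is inert to butyllithium and is released in the same final hydrogenolysis as the other aryl benzyl ether.

Step 10
Reactants: 11 (2S,3R)-2-Ar-3-(TBDPS-oxymethyl)-N-methoxy-N-methyloxolane-4-carboxamide; 13 2-(benzyloxy)-5-bromo-1,3-dimethoxybenzene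
Product: 15 Ar (2S,3R)-2-Ar-3-(TBDPS-oxymethyl)oxolan-4-yl ketone as a mixture of C4 epimers, via 4-benzyloxy-3,5-dimethoxyphenyllithium 14 (not isolated)
Conditions: 13, nBuLi, THF, −78 °C; then 11, −78 → −20 °C; aq NH4Cl
Reagents that add atoms: none
Why: Bromine–lithium exchange followed by the Weinreb ketone synthesis: the aryllithium adds once because the chelated tetrahedral intermediate survives until the aqueous quench, so the aryl ketone should form without over-addition.

Step 11
Reactants: 15 Ar (2S,3R)-2-Ar-3-(TBDPS-oxymethyl)oxolan-4-yl ketone (C4 epimers)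
Product: 16 Ar (2S,3R,4S)-2-Ar-3-(TBDPS-oxymethyl)oxolan-4-yl ketone (all-trans)
Conditions: DBU (0.3 equiv), CH2Cl2, rt
Reagents that add atoms: none
Why: Base-mediated epimerisation through the ketone enolate (thermodynamic equilibration) should move C4 to the 4S configuration with the aroyl group trans to the C3 substituent, and it is done before the alcohol is freed so that a 3,4-cis isomer cannot be trapped as a bicyclic hemiketal.

Step 12
Reactants: 16 Ar (2S,3R,4S)-2-Ar-3-(TBDPS-oxymethyl)oxolan-4-yl ketone
Product: 17 Ar (2S,3R,4S)-2-Ar-3-(hydroxymethyl)oxolan-4-yl ketone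
Conditions: Bu4NF, AcOH (1:1), THF, 0 °C → rt
Reagents that add atoms: none
Why: Fluoride-mediated desilylation, buffered with acetic acid so that the medium stays non-basic and C4 is not disturbed, frees the primary alcohol.

Step 13
Reactants: 17 Ar (2S,3R,4S)-2-Ar-3-(hydroxymethyl)oxolan-4-yl ketone
Product: 18 (4-hydroxy-3,5-dimethoxyphenyl)[(2S,3R,4S)-2-(4-hydroxy-3,5-dimethoxyphenyl)-3-(hydroxymethyl)oxolan-4-yl]methanone (target)
Conditions: H2 (1 atm), 10% Pd/C, EtOAc–MeOH, rt
Reagents that add atoms: none
Why: Catalytic hydrogenolysis cleaves the two aryl benzyl ethers, the most labile benzylic C–O bonds present, and stopping after two equivalents of hydrogen should leave the aryl ketone and the cyclic benzylic ether C2–O1 intact.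

**Compound list**

1 | syringaldehyde (4-hydroxy-3,5-dimethoxybenzaldehyde) | COc1cc(C=O)cc(OC)c1O | starting material
2 | 4-(benzyloxy)-3,5-dimethoxybenzaldehyde | COc1cc(C=O)cc(OC)c1OCc1ccccc1 | intermediate
3 | (E)-3-[4-(benzyloxy)-3,5-dimethoxyphenyl]prop-2-enal | COc1cc(/C=C/C=O)cc(OC)c1OCc1ccccc1 | intermediate
4 | dimethyl bromomalonate | COC(=O)C(Br)C(=O)OC | starting material
5 | dimethyl (2S,3R)-2-[4-(benzyloxy)-3,5-dimethoxyphenyl]-3-formylcyclopropane-1,1-dicarboxylate | COC(=O)C1(C(=O)OC)[C@H](c2cc(OC)c(OCc3ccccc3)c(OC)c2)[C@H]1C=O | intermediate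
6 | dimethyl (2S,3R)-2-[4-(benzyloxy)-3,5-dimethoxyphenyl]-3-(hydroxymethyl)cyclopropane-1,1-dicarboxylate | COC(=O)C1(C(=O)OC)[C@H](c2cc(OC)c(OCc3ccccc3)c(OC)c2)[C@H]1CO | intermediate
7 | dimethyl (2S,3R)-2-[4-(benzyloxy)-3,5-dimethoxyphenyl]-3-{[(tert-butyldiphenylsilyl)oxy]methyl}cyclopropane-1,1-dicarboxylate | COC(=O)C1(C(=O)OC)[C@H](c2cc(OC)c(OCc3ccccc3)c(OC)c2)[C@H]1CO[Si](c1ccccc1)(c1ccccc1)C(C)(C)C | intermediate
8 | formaldehyde (charged as its polymer paraformaldehyde) | C=O | starting material
9 | dimethyl (2S,3R)-2-[4-(benzyloxy)-3,5-dimethoxyphenyl]-3-{[(tert-butyldiphenylsilyl)oxy]methyl}oxolane-4,4-dicarboxylate | COC(=O)C1(C(=O)OC)CO[C@H](c2cc(OC)c(OCc3ccccc3)c(OC)c2)[C@H]1CO[Si](c1ccccc1)(c1ccccc1)C(C)(C)C | intermediate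
10 | methyl (2S,3R)-2-[4-(benzyloxy)-3,5-dimethoxyphenyl]-3-{[(tert-butyldiphenylsilyl)oxy]methyl}oxolane-4-carboxylate, C4 epimers | COC(=O)C1CO[C@H](c2cc(OC)c(OCc3ccccc3)c(OC)c2)[C@H]1CO[Si](c1ccccc1)(c1ccccc1)C(C)(C)C | intermediate
11 | (2S,3R)-2-[4-(benzyloxy)-3,5-dimethoxyphenyl]-3-{[(tert-butyldiphenylsilyl)oxy]methyl}-N-methoxy-N-methyloxolane-4-carboxamide, C4 epimers | CON(C)C(=O)C1CO[C@H](c2cc(OC)c(OCc3ccccc3)c(OC)c2)[C@H]1CO[Si](c1ccccc1)(c1ccccc1)C(C)(C)C | intermediate
12 | 4-bromo-2,6-dimethoxyphenol | COc1cc(Br)cc(OC)c1O | starting material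
13 | 2-(benzyloxy)-5-bromo-1,3-dimethoxybenzene | COc1cc(Br)cc(OC)c1OCc1ccccc1 | intermediate
14 | [4-(benzyloxy)-3,5-dimethoxyphenyl]lithium | [Li]c1cc(OC)c(OCc2ccccc2)c(OC)c1 | intermediate
15 | [4-(benzyloxy)-3,5-dimethoxyphenyl][(2S,3R)-2-[4-(benzyloxy)-3,5-dimethoxyphenyl]-3-{[(tert-butyldiphenylsilyl)oxy]methyl}oxolan-4-yl]methanone, C4 epimers | COc1cc(C(=O)C2CO[C@H](c3cc(OC)c(OCc4ccccc4)c(OC)c3)[C@H]2CO[Si](c2ccccc2)(c2ccccc2)C(C)(C)C)cc(OC)c1OCc1ccccc1 | intermediate
16 | [4-(benzyloxy)-3,5-dimethoxyphenyl][(2S,3R,4S)-2-[4-(benzyloxy)-3,5-dimethoxyphenyl]-3-{[(tert-butyldiphenylsilyl)oxy]methyl}oxolan-4-yl]methanone | COc1cc(C(=O)[C@@H]2CO[C@H](c3cc(OC)c(OCc4ccccc4)c(OC)c3)[C@H]2CO[Si](c2ccccc2)(c2ccccc2)C(C)(C)C)cc(OC)c1OCc1ccccc1 | intermediate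
17 | [4-(benzyloxy)-3,5-dimethoxyphenyl][(2S,3R,4S)-2-[4-(benzyloxy)-3,5-dimethoxyphenyl]-3-(hydroxymethyl)oxolan-4-yl]methanone | COc1cc(C(=O)[C@@H]2CO[C@H](c3cc(OC)c(OCc4ccccc4)c(OC)c3)[C@H]2CO)cc(OC)c1OCc1ccccc1 | intermediate
18 | (4-hydroxy-3,5-dimethoxyphenyl)[(2S,3R,4S)-2-(4-hydroxy-3,5-dimethoxyphenyl)-3-(hydroxymethyl)oxolan-4-yl]methanone | COc1cc(C(=O)[C@@H]2CO[C@H](c3cc(OC)c(O)c(OC)c3)[C@H]2CO)cc(OC)c1O | target

**Step count and risks**

Total steps: 13. Longest linear sequence: 12 (steps 1–8 and 10–13 from syringaldehyde; step 9 is a one-step side branch).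

Steps most likely to fail:

1. Step 6. Monomeric formaldehyde may be released too slowly or re-oligomerise, so the ring-opened zwitterion loses a proton to the styrene instead of being trapped. Equilibration at C2 may also stop short and leave the kinetic 2,3-cis adduct. The fallback sets out from 7 and returns at 9. Cu(OTf)2-catalysed ring opening of 7 with methanol in CH2Cl2 (nucleophilic opening of a donor–acceptor cyclopropane by an alcohol) would give dimethyl 2-[(2R)-1-[4-(benzyloxy)-3,5-dimethoxyphenyl]-3-[(tert-butyldiphenylsilyl)oxy]-1-methoxypropan-2-yl]propanedioate F1 as a mixture at the benzylic carbon. Aldol-type hydroxymethylation of its malonate C–H with aqueous formaldehyde and KHCO3 would give dimethyl 2-[(2R)-1-[4-(benzyloxy)-3,5-dimethoxyphenyl]-3-[(tert-butyldiphenylsilyl)oxy]-1-methoxypropan-2-yl]-2-(hydroxymethyl)propanedioate F2. BF3·OEt2 in CH2Cl2 at −20 °C would then ionise the benzylic methyl ether, and the primary hydroxyl would capture the cation to close the oxolane under thermodynamic control. This is the acid-mediated cycloetherification familiar from 2-aryl oxolane lignans, and it should give 2,3-trans 9.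

2. Step 10. The aryllithium may deprotonate C4 of the hindered amide instead of adding to it, returning starting material and opening the way to β-elimination of O1. The fallback sets out from 11 and returns at 15. Reduction of 11 with iBu2AlH in THF at −78 °C would give (2S,3R)-2-[4-(benzyloxy)-3,5-dimethoxyphenyl]-3-{[(tert-butyldiphenylsilyl)oxy]methyl}oxolane-4-carbaldehyde F3. Addition of 14 at −78 °C, much faster at an aldehyde than enolisation, would give [4-(benzyloxy)-3,5-dimethoxyphenyl][(2S,3R)-2-[4-(benzyloxy)-3,5-dimethoxyphenyl]-3-{[(tert-butyldiphenylsilyl)oxy]methyl}oxolan-4-yl]methanol F4 as a carbinol mixture. Dess–Martin oxidation (NaHCO3, CH2Cl2) would then give 15.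

3. Step 8. Aminolysis of the α-branched ester by the magnesium amide may be slower than enolisation, so conversion stalls or the ring opens on warming. The fallback sets out from 10 and returns at 11. Saponification with LiOH in THF–H2O at rt would give (2S,3R)-2-[4-(benzyloxy)-3,5-dimethoxyphenyl]-3-{[(tert-butyldiphenylsilyl)oxy]methyl}oxolane-4-carboxylic acid F5. Carbodiimide coupling (EDC·HCl, HOBt, iPr2NEt, CH2Cl2) with N,O-dimethylhydroxylamine hydrochloride would then give 11.

Further compounds

F1 | step 6 | dimethyl 2-[(2R)-1-[4-(benzyloxy)-3,5-dimethoxyphenyl]-3-[(tert-butyldiphenylsilyl)oxy]-1-methoxypropan-2-yl]propanedioate (C1 epimers) | COC(=O)C(C(=O)OC)[C@H](CO[Si](c1ccccc1)(c1ccccc1)C(C)(C)C)C(OC)c1cc(OC)c(OCc2ccccc2)c(OC)c1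
F2 | step 6 | dimethyl 2-[(2R)-1-[4-(benzyloxy)-3,5-dimethoxyphenyl]-3-[(tert-butyldiphenylsilyl)oxy]-1-methoxypropan-2-yl]-2-(hydroxymethyl)propanedioate (C1 epimers) | COC(=O)C(CO)(C(=O)OC)[C@H](CO[Si](c1ccccc1)(c1ccccc1)C(C)(C)C)C(OC)c1cc(OC)c(OCc2ccccc2)c(OC)c1
F3 | step 10 | (2S,3R)-2-[4-(benzyloxy)-3,5-dimethoxyphenyl]-3-{[(tert-butyldiphenylsilyl)oxy]methyl}oxolane-4-carbaldehyde (C4 epimers) | O=CC1CO[C@H](c2cc(OC)c(OCc3ccccc3)c(OC)c2)[C@H]1CO[Si](c1ccccc1)(c1ccccc1)C(C)(C)C
F4 | step 10 | [4-(benzyloxy)-3,5-dimethoxyphenyl][(2S,3R)-2-[4-(benzyloxy)-3,5-dimethoxyphenyl]-3-{[(tert-butyldiphenylsilyl)oxy]methyl}oxolan-4-yl]methanol (carbinol and C4 epimers) | COc1cc(C(O)C2CO[C@H](c3cc(OC)c(OCc4ccccc4)c(OC)c3)[C@H]2CO[Si](c2ccccc2)(c2ccccc2)C(C)(C)C)cc(OC)c1OCc1ccccc1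
F5 | step 8 | (2S,3R)-2-[4-(benzyloxy)-3,5-dimethoxyphenyl]-3-{[(tert-butyldiphenylsilyl)oxy]methyl}oxolane-4-carboxylic acid (C4 epimers) | OC(=O)C1CO[C@H](c2cc(OC)c(OCc3ccccc3)c(OC)c2)[C@H]1CO[Si](c1ccccc1)(c1ccccc1)C(C)(C)C
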